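Ring A (C4a, C5, C6, C7, C8, C8a) is built from open-chain parts. Because C6 carries piperidine C2'' between the oxygens on C5 and C7, ring A is a 2-substituted resorcinol, the pattern a vinylketene and a siloxyalkyne assemble. Light turns the diazoketone, a finished (2S) ring C with a diazoacetyl group on the future C8a, into a vinylketene; the siloxyalkyne, made from N-Boc-L-pipecolic acid, adds and the adduct reorganises to the phenol, so ring A forms in one operation with O1 locked para to the piperidine. C2 comes from a catalytic asymmetric aldol–cyclisation, C2'' from the chiral pool, and both phenol silyl ethers fall in a single last step.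

Key step: step 8

Remarks on the chemistry:
- Bond count: besides C5–C6, C7–C8 and C4a–C5, the 1,2-shift of the Wolff rearrangement makes C8–C8a (the former acyl–pyranone bond is broken), so four skeletal bonds form and ring A is the only ring closed.
- Protecting groups: the ring B phenol is carried as a TIPS ether, the same group the alkyne delivers to O7, so one buffered fluoride step frees both phenols and no hydrogenation is run next to the benzylic C2–O1 and C2''–N bonds; nitrogen stays Boc until after the annulation.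
- Assumption: the (S)-BINOL–Ti(OiPr)4 catalyst is taken to deliver the dienolate to the Si face of the aldehyde, as it does with related silyl nucleophiles; the sense is checked on the first run and (R)-BINOL used if it is opposite.

Step 1
Reactants: 1 4-hydroxybenzaldehyde
Product: 2 4-(triisopropylsilyloxy)benzaldehyde
Conditions: TIPSCl, imidazole, DMF, 25 °C
Reagents that add atoms: triisopropylsilyl chloride, CC(C)[Si](Cl)(C(C)C)C(C)C
Why: Imidazole-promoted O-silylation of a phenol is routine, and the TIPS ether is the same group that the alkyne will place on O7.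

Step 2
Reactants: 3 methyl 2,4-dioxopentanoate
Product: 4 methyl (2Z)-2,4-bis(trimethylsilyloxy)penta-2,4-dienoate
Conditions: TMSOTf (2.2 equiv), Et3N, Et2O, 0 → 25 °C; used crude
Reagents that add atoms: trimethylsilyl trifluoromethanesulfonate, C[Si](C)(C)OS(=O)(=O)C(F)(F)F
Why: Soft enolisation with silyl triflate and amine silylates the chelated C2 enol and then the methyl ketone, the standard way to 1,3-bis(silyloxy)dienes, giving a cross-conjugated diene whose terminal CH2 is the nucleophilic carbon.

Step 3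
Reactants: 2 4-(triisopropylsilyloxy)benzaldehyde; 4 methyl (2Z)-2,4-bis(trimethylsilyloxy)penta-2,4-dienoate
Product: 6 methyl (2S)-4-oxo-2-[4-(triisopropylsilyloxy)phenyl]-3,4-dihydro-2H-pyran-6-carboxylate, via silylated aldol adduct 5 (not isolated)
Conditions: (S)-BINOL (20 mol%), Ti(OiPr)4 (20 mol%), 4 Å MS, THF, −78 → −20 °C; then TFA, CH2Cl2, 0 °C, brief
Reagents that add atoms: none
Why: Catalytic asymmetric vinylogous Mukaiyama aldol (formal hetero-Diels–Alder) of a bis(silyloxy)diene, in which the titanium binaphtholate binds aldehyde 2 and should expose its Si face to the terminal diene carbon, setting C2 as (S) in 5, after which TFA lets the benzylic oxygen close onto the enol ether carbon with loss of hexamethyldisiloxane and without breaking a bond at the new stereocentre.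

Step 4
Reactants: 6 methyl (2S)-4-oxo-2-[4-(triisopropylsilyloxy)phenyl]-3,4-dihydro-2H-pyran-6-carboxylate
Product: 7 (2S)-4-oxo-2-[4-(triisopropylsilyloxy)phenyl]-3,4-dihydro-2H-pyran-6-carboxylic acid
Conditions: Me3SnOH, ClCH2CH2Cl, 70 °C; 5% aq. HCl wash
Reagents that add atoms: trimethyltin hydroxide, C[Sn](C)(C)O
Why: Trimethyltin hydroxide hydrolyses the activated acrylate-type methyl ester under near-neutral conditions (mild ester hydrolysis), which avoids the aqueous alkali that would open the dihydropyranone by β-elimination and racemise C2, and it should leave the aryl silyl ether alone.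

Step 5
Reactants: 7 (2S)-4-oxo-2-[4-(triisopropylsilyloxy)phenyl]-3,4-dihydro-2H-pyran-6-carboxylic acid
Product: 9 (2S)-6-(diazoacetyl)-2-[4-(triisopropylsilyloxy)phenyl]-2,3-dihydro-4H-pyran-4-one, via acid chloride 8 (not isolated)
Conditions: Me2C=C(Cl)NMe2, CH2Cl2, 0 → 25 °C; then TMSCHN2 (2 equiv), MeCN/THF, 0 °C
Reagents that add atoms: (trimethylsilyl)diazomethane, C[Si](C)(C)C=[N+]=[N-]
Why: Acylation of a diazoalkane by an acid chloride (first stage of the Arndt–Eistert sequence), in which the chloro-enamine makes 8 without releasing HCl so that the benzylic C2–O1 bond is not ionised, and the bulky silyl diazomethane should be acylated at carbon faster than it adds as a dipole to the trisubstituted, oxygen-substituted ring alkene, chloride then removing silicon to give 9.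

Step 6
Reactants: 10 (2S)-1-(tert-butoxycarbonyl)piperidine-2-carboxylic acid (N-Boc-L-pipecolic acid)
Product: 11 1-tert-butyl 2-methyl (2S)-piperidine-1,2-dicarboxylate
Conditions: MeI, K2CO3, DMF, 25 °C
Reagents that add atoms: iodomethane, CI
Why: SN2 O-methylation of the carboxylate with carbonate base leaves the carbamate and the α-stereocentre untouched.

Step 7
Reactants: 11 1-tert-butyl 2-methyl (2S)-piperidine-1,2-dicarboxylate
Product: 14 tert-butyl (2S)-2-[(triisopropylsilyloxy)ethynyl]piperidine-1-carboxylate, via dibromomethyl ketone 12 (not isolated), via lithium ynolate 13 (not isolated)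
Conditions: CH2Br2, LiTMP (lithium 2,2,6,6-tetramethylpiperidide, 2.1 equiv), THF, −78 °C; n-BuLi, −78 → 25 °C; TIPSCl, −78 → 0 °C
Reagents that add atoms: dibromomethane, BrCBr; triisopropylsilyl chloride, CC(C)[Si](Cl)(C(C)C)C(C)C
Why: Kowalski ester homologation stopped at the ynolate, in which dibromomethyllithium adds to the ester to give 12, 12 is enolised, and bromine–lithium exchange triggers the 1,2-shift of the piperidinyl carbon (retention at C2'') to ynolate 13, which the bulky silyl chloride traps on oxygen.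

Step 8
Reactants: 9 (2S)-6-(diazoacetyl)-2-[4-(triisopropylsilyloxy)phenyl]-2,3-dihydro-4H-pyran-4-one; 14 tert-butyl (2S)-2-[(triisopropylsilyloxy)ethynyl]piperidine-1-carboxylate (1.2 equiv)
Product: 19 tert-butyl (2S)-2-[(2S)-5-hydroxy-4-oxo-7-(triisopropylsilyloxy)-2-[4-(triisopropylsilyloxy)phenyl]-3,4-dihydro-2H-chromen-6-yl]piperidine-1-carboxylate, via vinylketene 15 (not isolated), via cyclobutenone 16 (not isolated), via dienylketene 17 (not isolated), via cyclohexadienone 18 (not isolated)
Conditions: hν (LED, ca. 400 nm), ClCH2CH2Cl, 25 °C; then 80 °C in the dark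
Reagents that add atoms: none
Why: This is the Danheiser benzannulation in its photo-Wolff form: excitation of 9 expels N2 and the pyranone carbon shifts from the acyl carbon to the former diazo carbon (making C8–C8a) to give vinylketene 15. The alkyne carbon remote from oxygen, the one bearing the piperidine, attacks the ketene carbonyl carbon in a [2+2] cycloaddition that forms C5–C6 and C7–C8 and gives cyclobutenone 16. Warming opens 16 by conrotatory 4π electrocyclic cleavage to dienylketene 17, and ring A closes by thermal disrotatory 6π electrocyclisation onto the pyranone CH carbon (C4a–C5), after which cyclohexadienone 18 tautomerises to the hydrogen-bonded C5 phenol. No lasting stereocentre is created, since the sp3 carbons of 16 and 18 are erased on aromatisation and C2 and C2'' are spectators under neutral, base-free conditions. The only selectivity needed is the orientation of the [2+2] step, secured by the oxygen-induced polarisation of the ynol ether against the electrophilic ketene carbon, which puts the piperidine on C6 between O5 and O7 and leaves O1 para to it. Long-wavelength light should be absorbed by the diazo chromophore alone, keeping the enone of 9 and the phenol of 19 out of the photochemistry.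

Step 9
Reactants: 19 tert-butyl (2S)-2-[(2S)-5-hydroxy-4-oxo-7-(triisopropylsilyloxy)-2-[4-(triisopropylsilyloxy)phenyl]-3,4-dihydro-2H-chromen-6-yl]piperidine-1-carboxylate
Product: 22 (2S)-5-hydroxy-6-[(2S)-1-methylpiperidin-2-yl]-7-(triisopropylsilyloxy)-2-[4-(triisopropylsilyloxy)phenyl]-2,3-dihydro-4H-chromen-4-one, via amine trifluoroacetate 20 (not isolated), via N-methyleneiminium ion 21 (not isolated)
Conditions: TFA, anisole, CH2Cl2, 0 °C, brief; evaporate; then 37% aq. HCHO, NaBH(OAc)3, Et3N (1 equiv), ClCH2CH2Cl, 0 → 25 °C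
Reagents that add atoms: formaldehyde, C=O
Why: Carbamate acidolysis (anisole traps the tert-butyl cation away from ring A) followed by reductive amination, in which the acetoxyborohydride reduces iminium ion 21 much faster than the hydrogen-bonded C4 ketone, and with O7 and O4' still silylated the formaldehyde should not aminomethylate C8 (Mannich reaction).

Step 10
Reactants: 22 (2S)-5-hydroxy-6-[(2S)-1-methylpiperidin-2-yl]-7-(triisopropylsilyloxy)-2-[4-(triisopropylsilyloxy)phenyl]-2,3-dihydro-4H-chromen-4-one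
Product: 23 (2S)-5,7-dihydroxy-2-(4-hydroxyphenyl)-6-[(2S)-1-methylpiperidin-2-yl]-2,3-dihydro-4H-chromen-4-one (CNP0146489.1)
Conditions: TBAF, AcOH (1:1), THF, 0 → 25 °C
Reagents that add atoms: none
Why: Fluoride cleaves both aryl silyl ethers, and the acetic acid buffer keeps the liberated phenoxides protonated so that the flavanone should not open to the chalcone (retro-oxa-Michael) and lose the C2 configuration.

Compound list
1 | 4-hydroxybenzaldehyde | O=Cc1ccc(O)cc1 | starting material
2 | 4-(triisopropylsilyloxy)benzaldehyde | O=Cc1ccc(O[Si](C(C)C)(C(C)C)C(C)C)cc1 | intermediate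
3 | methyl 2,4-dioxopentanoate | COC(=O)C(=O)CC(C)=O | starting material
4 | methyl (2Z)-2,4-bis(trimethylsilyloxy)penta-2,4-dienoate | C=C(O[Si](C)(C)C)/C=C(\O[Si](C)(C)C)C(=O)OC | intermediate
5 | methyl (2Z,6S)-4-oxo-2,6-bis(trimethylsilyloxy)-6-[4-(triisopropylsilyloxy)phenyl]hex-2-enoate (silylated aldol adduct) | COC(=O)/C(O[Si](C)(C)C)=C/C(=O)C[C@H](O[Si](C)(C)C)c1ccc(O[Si](C(C)C)(C(C)C)C(C)C)cc1 | intermediate (not isolated)
6 | methyl (2S)-4-oxo-2-[4-(triisopropylsilyloxy)phenyl]-3,4-dihydro-2H-pyran-6-carboxylate | COC(=O)C1=CC(=O)C[C@@H](c2ccc(O[Si](C(C)C)(C(C)C)C(C)C)cc2)O1 | intermediate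
7 | (2S)-4-oxo-2-[4-(triisopropylsilyloxy)phenyl]-3,4-dihydro-2H-pyran-6-carboxylic acid | OC(=O)C1=CC(=O)C[C@@H](c2ccc(O[Si](C(C)C)(C(C)C)C(C)C)cc2)O1 | intermediate
8 | (2S)-4-oxo-2-[4-(triisopropylsilyloxy)phenyl]-3,4-dihydro-2H-pyran-6-carbonyl chloride | ClC(=O)C1=CC(=O)C[C@@H](c2ccc(O[Si](C(C)C)(C(C)C)C(C)C)cc2)O1 | intermediate (not isolated)
9 | (2S)-6-(diazoacetyl)-2-[4-(triisopropylsilyloxy)phenyl]-2,3-dihydro-4H-pyran-4-one | [N-]=[N+]=CC(=O)C1=CC(=O)C[C@@H](c2ccc(O[Si](C(C)C)(C(C)C)C(C)C)cc2)O1 | intermediate (key-step precursor)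
10 | (2S)-1-(tert-butoxycarbonyl)piperidine-2-carboxylic acid | CC(C)(C)OC(=O)N1CCCC[C@H]1C(=O)O | starting material
11 | 1-tert-butyl 2-methyl (2S)-piperidine-1,2-dicarboxylate | CC(C)(C)OC(=O)N1CCCC[C@H]1C(=O)OC | intermediate
12 | tert-butyl (2S)-2-(2,2-dibromoacetyl)piperidine-1-carboxylate | CC(C)(C)OC(=O)N1CCCC[C@H]1C(=O)C(Br)Br | intermediate (not isolated)
13 | lithium 2-[(2S)-1-(tert-butoxycarbonyl)piperidin-2-yl]ethynolate | CC(C)(C)OC(=O)N1CCCC[C@H]1C#C[O-].[Li+] | intermediate (not isolated)
14 | tert-butyl (2S)-2-[(triisopropylsilyloxy)ethynyl]piperidine-1-carboxylate | CC(C)(C)OC(=O)N1CCCC[C@H]1C#CO[Si](C(C)C)(C(C)C)C(C)C | intermediate (key-step precursor)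
15 | (2S)-6-(2-oxoethenyl)-2-[4-(triisopropylsilyloxy)phenyl]-2,3-dihydro-4H-pyran-4-one (vinylketene) | O=C=CC1=CC(=O)C[C@@H](c2ccc(O[Si](C(C)C)(C(C)C)C(C)C)cc2)O1 | intermediate (not isolated)
16 | cyclobut-2-en-1-one bearing the (2S)-N-Boc-piperidin-2-yl group on C2, OTIPS on C3 and the (2S)-pyranon-6-yl group on C4 (mixture at C4) | CC(C)(C)OC(=O)N1CCCC[C@H]1C1=C(O[Si](C(C)C)(C(C)C)C(C)C)C(C1=O)C1=CC(=O)C[C@@H](c2ccc(O[Si](C(C)C)(C(C)C)C(C)C)cc2)O1 | intermediate (not isolated)
17 | dienylketene O=C=C(piperidinyl)–C(OTIPS)=CH–(pyranon-6-yl) from ring opening of 16 | CC(C)(C)OC(=O)N1CCCC[C@H]1C(=C=O)C(O[Si](C(C)C)(C(C)C)C(C)C)=CC1=CC(=O)C[C@@H](c2ccc(O[Si](C(C)C)(C(C)C)C(C)C)cc2)O1 | intermediate (not isolated)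
18 | 4a-H cyclohexadienone tautomer of 19 (mixture at C4a) | CC(C)(C)OC(=O)N1CCCC[C@H]1C1=C(O[Si](C(C)C)(C(C)C)C(C)C)C=C2O[C@H](c3ccc(O[Si](C(C)C)(C(C)C)C(C)C)cc3)CC(=O)C2C1=O | intermediate (not isolated)
19 | tert-butyl (2S)-2-[(2S)-5-hydroxy-4-oxo-7-(triisopropylsilyloxy)-2-[4-(triisopropylsilyloxy)phenyl]-3,4-dihydro-2H-chromen-6-yl]piperidine-1-carboxylate | CC(C)(C)OC(=O)N1CCCC[C@H]1c1c(O[Si](C(C)C)(C(C)C)C(C)C)cc2c(c1O)C(=O)C[C@@H](c1ccc(O[Si](C(C)C)(C(C)C)C(C)C)cc1)O2 | intermediate (key-step product)
20 | (2S)-5-hydroxy-6-[(2S)-piperidin-2-yl]-7-(triisopropylsilyloxy)-2-[4-(triisopropylsilyloxy)phenyl]-2,3-dihydro-4H-chromen-4-one trifluoroacetate | N1CCCC[C@H]1c1c(O[Si](C(C)C)(C(C)C)C(C)C)cc2c(c1O)C(=O)C[C@@H](c1ccc(O[Si](C(C)C)(C(C)C)C(C)C)cc1)O2.OC(=O)C(F)(F)F | intermediate (not isolated)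
21 | N-methyleneiminium ion of the amine in 20 | C=[N+]1CCCC[C@H]1c1c(O[Si](C(C)C)(C(C)C)C(C)C)cc2c(c1O)C(=O)C[C@@H](c1ccc(O[Si](C(C)C)(C(C)C)C(C)C)cc1)O2 | intermediate (not isolated)
22 | (2S)-5-hydroxy-6-[(2S)-1-methylpiperidin-2-yl]-7-(triisopropylsilyloxy)-2-[4-(triisopropylsilyloxy)phenyl]-2,3-dihydro-4H-chromen-4-one | CN1CCCC[C@H]1c1c(O[Si](C(C)C)(C(C)C)C(C)C)cc2c(c1O)C(=O)C[C@@H](c1ccc(O[Si](C(C)C)(C(C)C)C(C)C)cc1)O2 | intermediate
23 | (2S)-5,7-dihydroxy-2-(4-hydroxyphenyl)-6-[(2S)-1-methylpiperidin-2-yl]-2,3-dihydro-4H-chromen-4-one | CN1CCCC[C@H]1c1c(O)cc2c(c1O)C(=O)C[C@@H](c1ccc(O)cc1)O2 | target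

Total step count: 10. Longest linear sequence: 7 steps (1, 3, 4, 5, 8, 9, 10; the line through diene 4 is equally long).

Steps most likely to fail

1. Step 8. The ketene may form but not be captured: light may be taken up by the enone or by the accumulating product, the ketene may dimerise while the [2+2] at the hindered alkyne is slow, or the siloxy-cyclobutenone may resist opening. The fallback makes the same ketene in the dark and at low concentration. It sets out from 9: silver-benzoate-catalysed Wolff rearrangement in wet THF (AgO2CPh, Et3N, THF/H2O, 25 °C; Arndt–Eistert homologation) should give 2-[(2S)-4-oxo-2-[4-(triisopropylsilyloxy)phenyl]-3,4-dihydro-2H-pyran-6-yl]acetic acid F1. The chloro-enamine used in step 5 converts it into 2-[(2S)-4-oxo-2-[4-(triisopropylsilyloxy)phenyl]-3,4-dihydro-2H-pyran-6-yl]acetyl chloride F2. Slow addition of F2 to 14 and Et3N in toluene at 80 °C generates 15 by dehydrochlorination, and the same cycloaddition and electrocyclisation cascade rejoins the route at 19.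

2. Step 3. Facial discrimination may be poor with the ester-bearing diene, or the diene may be desilylated faster than it adds. The fallback sets C2 by reagent control and builds the ring by Claisen condensation. It sets out from 2: Brown allylation ((−)-Ipc2B(allyl), Et2O, −78 °C; ethanolamine work-up) should give (1S)-1-[4-(triisopropylsilyloxy)phenyl]but-3-en-1-ol F3. Tsuji–Wacker oxidation (PdCl2, CuCl, O2, DMF/H2O) gives (4S)-4-hydroxy-4-[4-(triisopropylsilyloxy)phenyl]butan-2-one F4. Its alkoxide–enolate dianion (LiN(SiMe3)2, 2.2 equiv, THF, −78 °C) is acylated at the methyl terminus with dimethyl oxalate to give methyl (6S)-6-hydroxy-2,4-dioxo-6-[4-(triisopropylsilyloxy)phenyl]hexanoate F5. Brief TFA in CH2Cl2 cyclodehydrates F5 and the route is rejoined at 6.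

3. Step 7. The carbenoid shift may be incomplete, butyllithium may attack the carbamate, or silylation may go to carbon and give a silylketene. The fallback makes the ynolate by oxidation of an acetylide instead. It sets out from 11: i-Bu2AlH (toluene, −78 °C) gives tert-butyl (2S)-2-formylpiperidine-1-carboxylate F6. Seyferth–Gilbert homologation with the Ohira–Bestmann reagent (dimethyl (1-diazo-2-oxopropyl)phosphonate, K2CO3, MeOH, 0 °C, kept cold to protect the α-stereocentre) gives tert-butyl (2S)-2-ethynylpiperidine-1-carboxylate F7. Deprotonation (LiN(SiMe3)2, THF, −78 °C), oxygen transfer from LiOOtBu to give ynolate 13, and silylation with TIPSOTf rejoin the route at 14.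

Further compounds
F1 | step 8 | 2-[(2S)-4-oxo-2-[4-(triisopropylsilyloxy)phenyl]-3,4-dihydro-2H-pyran-6-yl]acetic acid | OC(=O)CC1=CC(=O)C[C@@H](c2ccc(O[Si](C(C)C)(C(C)C)C(C)C)cc2)O1
F2 | step 8 | 2-[(2S)-4-oxo-2-[4-(triisopropylsilyloxy)phenyl]-3,4-dihydro-2H-pyran-6-yl]acetyl chloride | ClC(=O)CC1=CC(=O)C[C@@H](c2ccc(O[Si](C(C)C)(C(C)C)C(C)C)cc2)O1
F3 | step 3 | (1S)-1-[4-(triisopropylsilyloxy)phenyl]but-3-en-1-ol | C=CC[C@H](O)c1ccc(O[Si](C(C)C)(C(C)C)C(C)C)cc1
F4 | step 3 | (4S)-4-hydroxy-4-[4-(triisopropylsilyloxy)phenyl]butan-2-one | CC(=O)C[C@H](O)c1ccc(O[Si](C(C)C)(C(C)C)C(C)C)cc1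
F5 | step 3 | methyl (6S)-6-hydroxy-2,4-dioxo-6-[4-(triisopropylsilyloxy)phenyl]hexanoate | COC(=O)C(=O)CC(=O)C[C@H](O)c1ccc(O[Si](C(C)C)(C(C)C)C(C)C)cc1
F6 | step 7 | tert-butyl (2S)-2-formylpiperidine-1-carboxylate | CC(C)(C)OC(=O)N1CCCC[C@H]1C=O
F7 | step 7 | tert-butyl (2S)-2-ethynylpiperidine-1-carboxylate | CC(C)(C)OC(=O)N1CCCC[C@H]1C#C
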